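A direct plan would C-acylate the tetralithium polyanion of 2',4',6'-trihydroxyacetophenone A1 with 3,4-bis(benzyloxy)benzoyl chloride A2, made from the corresponding acid, to give the β-diketone A3. It would then cyclodehydrate A3 to 3',4'-di-O-benzylluteolin A4, sulfate A4 at O7 to the potassium salt A5, and finally debenzylate by hydrogenolysis and acidify.
Its weakest steps would be:
- the enolate C-acylation of A1 with A2 that joins the halves, because of excess strong base, a poorly soluble polyanion and competing O-acylation;
- the hydrogenolysis of the sulfated flavone A5, because C2=C3 could be reduced and the polar salt would adsorb on the catalyst;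
- the acid chloride formation leading to A2, which would add a step but no skeleton.

The route rests on disconnecting the C2–C1' bond between rings C and B. Ring C is closed first, on ring A alone, and ring B is then attached to the unfunctionalised C2–H of 5,7-dihydroxychromone by an aerobic oxidative Heck arylation with a boronate that itself comes from C–H borylation of catechol diacetate. The step exploits the O1–C2=C3–C4=O vinylogous ester: aryl is delivered to the β-carbon C2 and palladium to the enolisable C3, so one operation completes the flavone skeleton with both ring-A hydroxyls free. No enolate acylation or acid chloride is needed, and the catechol acetates fall to ammonia, so no hydrogenolysis follows sulfation.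

Key step: step 3

Assumption: the target is taken as the free hydrogen sulfate as drawn; since aryl hydrogen sulfates hydrolyse readily as free acids, the acid form would be generated cold in the last operation and lyophilised at once. The target has no stereocentre.

Step 1
Reactants: 1 2',4',6'-trihydroxyacetophenone (dried)
Product: 3 5,7-dihydroxy-4H-chromen-4-one, via 4-ethoxy-5,7-dihydroxychromenylium triflate 2 (not isolated)
Conditions: HC(OEt)3 (6 equiv), TfOH (1.1 equiv), 0 °C to rt, 12 h; then H2O, 90 °C, 20 min; cool, filter
Reagents that add atoms: triethyl orthoformate, CCOC(OCC)OCC (supplies C2); trifluoromethanesulfonic acid, O=S(=O)(O)C(F)(F)F (its anion stays only in intermediate 2); water, O (supplies the C4 carbonyl oxygen when the 4-ethoxy group is displaced)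
Why: Acid-mediated orthoformate condensation at the acetyl methyl group, with ring closure by either of the two equivalent ortho-hydroxyls, should give the 4-ethoxy-1-benzopyrylium salt, whose hydrolysis (chromone synthesis via a benzopyrylium salt) delivers the pyranone with C2–H and C3–H free; no stereocentre is formed.

Step 2
Reactants: 4 1,2-phenylene diacetate (catechol diacetate)
Product: 5 4-(4,4,5,5-tetramethyl-1,3,2-dioxaborolan-2-yl)-1,2-phenylene diacetate
Conditions: B2pin2 (0.55 equiv), [Ir(OMe)(cod)]2 (1.5 mol %), 4,4'-di-tert-butyl-2,2'-bipyridine (3 mol %), THF, 70 °C, 16 h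
Reagents that add atoms: bis(pinacolato)diboron, CC1(C)OB(B2OC(C)(C)C(C)(C)O2)OC1(C)C
Why: Aromatic C–H borylation under [Ir(OMe)(cod)]2/bipyridine catalysis (Hartwig–Miyaura borylation) is sterically controlled, and in a 1,2-disubstituted benzene the only C–H bonds without an ortho substituent are the equivalent C4/C5 positions, which is the future C1' (para to O4', meta to O3'); aryl esters are tolerated.

Step 3
Reactants: 3 5,7-dihydroxy-4H-chromen-4-one; 5 4-(4,4,5,5-tetramethyl-1,3,2-dioxaborolan-2-yl)-1,2-phenylene diacetate
Product: 6 4-(5,7-dihydroxy-4-oxo-4H-chromen-2-yl)-1,2-phenylene diacetate (3',4'-di-O-acetylluteolin)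
Conditions: 5 (1.8 equiv), Pd(OAc)2 (10 mol %), 2,9-dimethyl-1,10-phenanthroline (12 mol %), O2 (1 atm), DMF, 80 °C, 24 h
Reagents that add atoms: none
Why: Transmetalation of 5 to the phenanthroline-ligated divalent palladium acetate gives an aryl–palladium species that adds syn across C2=C3 of 3 with the aryl group on the β-carbon C2 and palladium on C3; the C3–palladium enolate epimerises through its O-bound form, syn β-hydride elimination of H–C2 restores the pyranone, and O2 reoxidises zerovalent palladium. The closest known reaction type is the oxidative (boron) Heck arylation of chromones and other cyclic enones with arylboron reagents. No ring is closed and no stereocentre survives, since the transient C2 centre is destroyed in the elimination. The step needs arylation at C2 and not C3, with ring A untouched: the O1–C2=C3–C4=O vinylogous ester polarises the alkene so that insertion places the metal at the enolisable C3, the C5–OH···O=C4 hydrogen bond raises the acceptor character, and ring A offers no competing alkene. Ring B regiochemistry is fixed by the C–B bond of 5, and any flavanone formed by protonolysis of the enolate should be dehydrogenated by the same catalyst under O2.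

Step 4
Reactants: 6 4-(5,7-dihydroxy-4-oxo-4H-chromen-2-yl)-1,2-phenylene diacetate
Product: 7 tributylammonium 2-(3,4-diacetoxyphenyl)-5-hydroxy-4-oxo-4H-chromen-7-yl sulfate
Conditions: Bu3N·SO3 (1.5 equiv), MeCN, 50 °C, 4 h; SiO2 (CH2Cl2/MeOH)
Reagents that add atoms: sulfur trioxide–tributylamine complex, CCCC[N+](CCCC)(CCCC)S(=O)(=O)[O-]
Why: O-sulfation with a sulfur trioxide–amine complex should take the acidic, unhindered 7-OH, because the 5-OH is locked in a hydrogen bond to the C4 carbonyl and the catechol is acetylated; the lipophilic tributylammonium salt can be purified on silica.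

Step 5
Reactants: 7 tributylammonium 2-(3,4-diacetoxyphenyl)-5-hydroxy-4-oxo-4H-chromen-7-yl sulfate
Product: 9 luteolin 7-sulfate [2-(3,4-dihydroxyphenyl)-5-hydroxy-4-oxo-4H-chromen-7-yl hydrogen sulfate], via tributylammonium luteolin 7-sulfate 8 (not isolated)
Conditions: NH3 (7 M in MeOH), Ar, 0 °C, 2 h; evaporate; then sulfonic acid cation-exchange resin (H+ form), H2O–MeOH, 0 °C; filter, lyophilise at once
Reagents that add atoms: none
Why: Ammonolysis of the two aryl acetates (acyl transfer to ammonia) proceeds under conditions to which aryl sulfate monoester anions are inert, and cation exchange on a sulfonic acid resin should then give the hydrogen sulfate without excess mineral acid; no stereocentre exists in the target.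

Compound list

1 | 2',4',6'-trihydroxyacetophenone | CC(=O)c1c(O)cc(O)cc1O | starting material
2 | 4-ethoxy-5,7-dihydroxychromenylium trifluoromethanesulfonate | CCOc1cc[o+]c2cc(O)cc(O)c12.O=S(=O)([O-])C(F)(F)F | intermediate
3 | 5,7-dihydroxy-4H-chromen-4-one | O=c1ccoc2cc(O)cc(O)c12 | intermediate
4 | 1,2-phenylene diacetate (catechol diacetate) | CC(=O)Oc1ccccc1OC(C)=O | starting material
5 | 4-(4,4,5,5-tetramethyl-1,3,2-dioxaborolan-2-yl)-1,2-phenylene diacetate | CC(=O)Oc1ccc(B2OC(C)(C)C(C)(C)O2)cc1OC(C)=O | intermediate
6 | 4-(5,7-dihydroxy-4-oxo-4H-chromen-2-yl)-1,2-phenylene diacetate (3',4'-di-O-acetylluteolin) | CC(=O)Oc1ccc(-c2cc(=O)c3c(O)cc(O)cc3o2)cc1OC(C)=O | intermediate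
7 | tributylammonium 2-(3,4-diacetoxyphenyl)-5-hydroxy-4-oxo-4H-chromen-7-yl sulfate | CC(=O)Oc1ccc(-c2cc(=O)c3c(O)cc(OS(=O)(=O)[O-])cc3o2)cc1OC(C)=O.CCCC[NH+](CCCC)CCCC | intermediate
8 | tributylammonium luteolin 7-sulfate | O=c1cc(-c2ccc(O)c(O)c2)oc2cc(OS(=O)(=O)[O-])cc(O)c12.CCCC[NH+](CCCC)CCCC | intermediate
9 | luteolin 7-sulfate | O=c1cc(-c2ccc(O)c(O)c2)oc2cc(OS(=O)(=O)O)cc(O)c12 | target

Total step count: 5. Longest linear sequence: 4 steps (steps 1, 3, 4 and 5; step 2 is a one-step branch).

Steps most likely to fail

Step 3. The C3–palladium enolate may be protonated faster than it undergoes β-hydride elimination, the boronate may be consumed by oxidative deborylation or homocoupling, or insertion into the electron-rich chromone may stall. Fallback: from 3 and 5, the union would be split into a redox-neutral conjugate addition (Pd(O2CCF3)2, 2,2'-bipyridine, water, 1,2-dichloroethane, 60 °C). This stops at the flavanone, racemic 4-(5,7-dihydroxy-4-oxochroman-2-yl)-1,2-phenylene diacetate F1. A separate dehydrogenation of F1 with iodine in pyridine at 90 °C would then return to the route at 6.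

Step 5. The aryl hydrogen sulfate may lose its sulfate by acid-catalysed hydrolysis during proton exchange and concentration, and the catecholate may be oxidised by air during ammonolysis. Fallback: from 7, saponification and cation exchange in one operation with Ba(OH)2 in degassed aqueous methanol at 0 °C (tributylamine extracted, excess base removed with CO2) would give barium bis(luteolin 7-sulfate) F2, which can be purified as a neutral salt. Titration of F2 with exactly one equivalent of H2SO4 per barium at 0 °C would precipitate BaSO4 and leave the free acid in the filtrate for immediate lyophilisation, returning to the route at 9.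

Step 4. Over-sulfation at O5, or amine-promoted migration of an acetyl group from the catechol to O7 before sulfation, would give isomeric salts that are hard to separate. Fallback: from 3, the order of events would be reversed. The same sulfur trioxide–tributylamine complex would sulfate the chromone at O7, where the hydrogen-bonded O5 is the only other hydroxyl and no acetate is present, to give tributylammonium 5-hydroxy-4-oxo-4H-chromen-7-yl sulfate F3. Oxidative arylation of F3 with 5 under the conditions of step 3 would then return to the route at 7.

Further compounds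

F1 | step 3 | rac-4-(5,7-dihydroxy-4-oxochroman-2-yl)-1,2-phenylene diacetate (racemic at C2) | CC(=O)Oc1ccc(C2CC(=O)c3c(O)cc(O)cc3O2)cc1OC(C)=O
F2 | step 5 | barium bis(luteolin 7-sulfate) | [Ba+2].O=c1cc(-c2ccc(O)c(O)c2)oc2cc(OS(=O)(=O)[O-])cc(O)c12.O=c1cc(-c2ccc(O)c(O)c2)oc2cc(OS(=O)(=O)[O-])cc(O)c12
F3 | step 4 | tributylammonium 5-hydroxy-4-oxo-4H-chromen-7-yl sulfate | O=c1ccoc2cc(OS(=O)(=O)[O-])cc(O)c12.CCCC[NH+](CCCC)CCCC
A1 | direct plan | tetralithium polyanion of 2',4',6'-trihydroxyacetophenone | [Li+].[Li+].[Li+].[Li+].C=C([O-])c1c([O-])cc([O-])cc1[O-]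
A2 | direct plan | 3,4-bis(benzyloxy)benzoyl chloride | O=C(Cl)c1ccc(OCc2ccccc2)c(OCc2ccccc2)c1
A3 | direct plan | 1-[3,4-bis(benzyloxy)phenyl]-3-(2,4,6-trihydroxyphenyl)propane-1,3-dione | O=C(CC(=O)c1c(O)cc(O)cc1O)c1ccc(OCc2ccccc2)c(OCc2ccccc2)c1
A4 | direct plan | 2-[3,4-bis(benzyloxy)phenyl]-5,7-dihydroxy-4H-chromen-4-one (3',4'-di-O-benzylluteolin) | O=c1cc(-c2ccc(OCc3ccccc3)c(OCc3ccccc3)c2)oc2cc(O)cc(O)c12
A5 | direct plan | potassium 2-[3,4-bis(benzyloxy)phenyl]-5-hydroxy-4-oxo-4H-chromen-7-yl sulfate | O=c1cc(-c2ccc(OCc3ccccc3)c(OCc3ccccc3)c2)oc2cc(OS(=O)(=O)[O-])cc(O)c12.[K+]
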